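**Retrosynthetic overview**

- The last operation only unmasks the phenol. The isovanillate ester is put on the acyclic chain early, and the arene is bought (isovanillic acid).
- Key disconnection: the C7–C8 σ-bond of the 3,10,10-trimethyl-7-methylidenecycloundeca-3,8-diene ring, i.e. the bond between the methylidene-bearing ring carbon and the neighbouring ring CH=. In the forward sense an acyclic 2-bromo-1-alkene closes onto a vinyl group by a Mizoroki–Heck macrocyclisation, which should give the carbocycle, the exocyclic methylene and the (E)-C8=C9 alkene in one operation at the oxidation level of the target.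
- Enabling feature: ring carbon C10 is quaternary (CMe2) and sits directly next to the C8=C9 ring alkene. A vinyl group on this carbon cannot isomerise, its internal carbon is shielded so that palladium must add in the endo sense, and the resulting σ-alkylpalladium at C9 has β-hydrogens only on C8, so only the 2-substituted 1,3-diene of the target can form.
- The acyclic bromotriene comes from Negishi sp2–sp3 coupling (ring bond C4–C5) of an (E)-iodoalkene with a 3-bromobut-3-enylzinc reagent. The (E)-C3=C4 alkene comes from Zr-catalysed carboalumination of a homopropargylic alcohol, and the C1 stereocentre from catalytic asymmetric propargylboration of 3,3-dimethylpent-4-enal.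
- Ring order: the 11-membered carbocycle is the only ring that is made, and it is closed last (step 8).

Key step: step 8

Remark: the facial sense of step 2 is assigned by analogy with the accepted two-point binding model for phosphoric-acid-catalysed allyl- and propargylboration; the configuration of 5 would be confirmed by Mosher ester analysis, and the enantiomeric catalyst used if the sense were opposite.
Remark: spent aluminium, zinc, silver and chromium reagents are written as their simplest salts after aqueous work-up.

**Route**

Step 1
Reactants: 1 methyl 3,3-dimethylpent-4-enoate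
Product: 2 3,3-dimethylpent-4-enal
Conditions: DIBAL-H (1.05 equiv), CH2Cl2, −78 °C; MeOH quench, aq. Rochelle salt; product kept as a concentrated solution (volatile)
Reagents that add atoms: none
Why: Partial ester reduction with DIBAL-H should stop at the aldehyde because the aluminium hemiacetal is stable at −78 °C and collapses only on work-up, while the vinyl group is inert to the hydride.

Step 2
Reactants: 2 3,3-dimethylpent-4-enal; 3 allenylboronic acid pinacol ester
Product: 5 (S)-6,6-dimethyloct-7-en-1-yn-4-ol, via pinacol borate 4 (not isolated)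
Conditions: (S)-TRIP phosphoric acid (5 mol%), 4 Å MS, toluene, −20 °C; aq. NaHCO3 work-up
Reagents that add atoms: none
Why: Chiral-phosphoric-acid-catalysed asymmetric propargylboration, in which the allenylboronate should add in the SE2′ sense through a closed six-membered chair transition state and the (S)-catalyst should direct addition to the Si face of the aldehyde, setting the (S)-carbinol centre.

Step 3
Reactants: 5 (S)-6,6-dimethyloct-7-en-1-yn-4-ol
Product: 7 (1E,4R)-1-iodo-2,6,6-trimethylocta-1,7-dien-4-ol, via alkenylalane 6 (not isolated)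
Conditions: Me3Al (3 equiv), Cp2ZrCl2 (0.3 equiv), CH2Cl2, 0 °C → rt; then I2, THF, −30 → 0 °C; aq. Rochelle salt/Na2S2O3
Reagents that add atoms: trimethylaluminium, C[Al](C)C; iodine, II
Why: Negishi zirconium-catalysed carboalumination should add methyl and aluminium syn across the terminal alkyne with methyl on the internal carbon, and iodinolysis with retention then gives the (E)-iodoalkene, the hydroxyl being carried as its aluminium alkoxide and the stereocentre untouched (the descriptor changes to R only through the CIP priority of iodine).

Step 4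
Reactants: 8 isovanillic acid (3-hydroxy-4-methoxybenzoic acid)
Product: 10 3-[(tert-butyldimethylsilyl)oxy]-4-methoxybenzoic acid, via bis-silyl derivative 9 (not isolated)
Conditions: TBSCl (2.3 equiv), imidazole, DMF, rt; then AcOH/THF/H2O, rt
Reagents that add atoms: tert-butyldimethylsilyl chloride, CC(C)(C)[Si](C)(C)Cl
Why: Exhaustive silylation followed by selective hydrolysis of the much more labile silyl ester should leave only the aryl silyl ether in place.

Step 5
Reactants: 7 (1E,4R)-1-iodo-2,6,6-trimethylocta-1,7-dien-4-ol; 10 3-[(tert-butyldimethylsilyl)oxy]-4-methoxybenzoic acid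
Product: 11 (1E,4R)-1-iodo-2,6,6-trimethylocta-1,7-dien-4-yl 3-[(tert-butyldimethylsilyl)oxy]-4-methoxybenzoate
Conditions: DCC (1.3 equiv), DMAP (0.2 equiv), CH2Cl2, 0 °C → rt
Reagents that add atoms: none
Why: Steglich esterification acylates the secondary alcohol at oxygen, so the C–O bond of the stereocentre is not broken and the configuration is retained.

Step 6
Reactants: 12 3-bromobut-3-en-1-ol
Product: 13 2-bromo-4-iodobut-1-ene
Conditions: I2, PPh3, imidazole, CH2Cl2, 0 °C → rt, dark
Reagents that add atoms: iodine, II
Why: Appel-type iodination should convert the primary alcohol by SN2 displacement of the oxyphosphonium group without touching the bromoalkene.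

Step 7
Reactants: 11 (1E,4R)-1-iodo-2,6,6-trimethylocta-1,7-dien-4-yl 3-[(tert-butyldimethylsilyl)oxy]-4-methoxybenzoate; 13 2-bromo-4-iodobut-1-ene
Product: 15 (5S,7E)-11-bromo-3,3,7-trimethyldodeca-1,7,11-trien-5-yl 3-[(tert-butyldimethylsilyl)oxy]-4-methoxybenzoate, via alkylzinc iodide 14 (not isolated)
Conditions: 13 (1.6 equiv), Zn dust (TMSCl/1,2-dibromoethane-activated), THF, 35 °C; then 11, Pd(PPh3)4 (5 mol%), THF, rt
Reagents that add atoms: zinc, [Zn] (retained in 14 only)
Why: Negishi coupling of a homoallylzinc reagent with an alkenyl iodide should proceed with retention of the (E) geometry, because zinc inserts only into the primary C–I bond and Pd(0) adds to the alkenyl C–I bond much faster than to the 1,1-disubstituted C–Br bond at room temperature.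

Step 8
Reactants: 15 (5S,7E)-11-bromo-3,3,7-trimethyldodeca-1,7,11-trien-5-yl 3-[(tert-butyldimethylsilyl)oxy]-4-methoxybenzoate
Product: 16 (1S,3E,8E)-3,10,10-trimethyl-7-methylidenecycloundeca-3,8-dien-1-yl 3-[(tert-butyldimethylsilyl)oxy]-4-methoxybenzoate
Conditions: Pd(OAc)2 (15 mol%), PPh3 (45 mol%), Ag2CO3 (2 equiv), MeCN, 70 °C, 2 mM, syringe-pump addition
Reagents that add atoms: none
Why: Pd(0) inserts into the C–Br bond of the 2-bromo-1-alkene, silver abstracts the halide, the alkenylpalladium adds syn to the vinyl group at its terminal CH2, and syn β-hydride elimination forms the C7–C8 bond and the (E)-C8=C9 alkene in one catalytic event (intramolecular Mizoroki–Heck reaction). The closest known reaction type is the macrocyclising Heck reaction of alkenyl halides with terminal alkenes to give ring dienes, which has been used for rings of eleven and more members. The carbocycle closes in the 11-endo-trig mode, because the internal vinyl carbon is shielded by the adjacent quaternary CMe2 carbon, which disfavours the 10-exo mode. No stereocentre is created, the (S)-ester centre is remote and untouched, and the (E) geometry of the new ring alkene should follow from syn elimination through the rotamer that places the CMe2 carbon and the diene carbon anti. The step needs cyclisation to win over oligomerisation, which the 2 mM pseudo-high dilution and the gem-dimethyl turn element should secure, and it needs one sense of β-hydride elimination without later migration, which is secured because the palladium-bearing carbon has hydrogens only on the newly bonded CH2 and because Ag2CO3 removes the palladium hydride quickly. The trisubstituted (E)-alkene should not compete, since it could only be reached by 4-exo or 5-endo closure.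

Step 9
Reactants: 16 (1S,3E,8E)-3,10,10-trimethyl-7-methylidenecycloundeca-3,8-dien-1-yl 3-[(tert-butyldimethylsilyl)oxy]-4-methoxybenzoate
Product: 17 (1S,3E,8E)-3,10,10-trimethyl-7-methylidenecycloundeca-3,8-dien-1-yl 3-hydroxy-4-methoxybenzoate (target)
Conditions: TBAF, AcOH (1:1), THF, 0 °C
Reagents that add atoms: none
Why: Buffered fluoride should cleave the aryl silyl ether selectively, leaving the benzoate ester, the diene and the stereocentre untouched.

**Compound list**

1 | methyl 3,3-dimethylpent-4-enoate | COC(=O)CC(C)(C)C=C | starting material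
2 | 3,3-dimethylpent-4-enal | O=CCC(C)(C)C=C | intermediate
3 | allenylboronic acid pinacol ester (4,4,5,5-tetramethyl-2-(propa-1,2-dien-1-yl)-1,3,2-dioxaborolane) | C=C=CB1OC(C)(C)C(C)(C)O1 | starting material
4 | (S)-2-[(6,6-dimethyloct-7-en-1-yn-4-yl)oxy]-4,4,5,5-tetramethyl-1,3,2-dioxaborolane (pinacol borate of 5) | C#CC[C@H](OB1OC(C)(C)C(C)(C)O1)CC(C)(C)C=C | intermediate
5 | (S)-6,6-dimethyloct-7-en-1-yn-4-ol | C#CC[C@H](O)CC(C)(C)C=C | intermediate
6 | (E)-alkenyldimethylalane of 5, with the hydroxyl as its dimethylaluminium alkoxide (Al cis to the new methyl; carbinol configuration as in 5) | C[Al](C)/C=C(\C)C[C@H](O[Al](C)C)CC(C)(C)C=C | intermediate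
7 | (1E,4R)-1-iodo-2,6,6-trimethylocta-1,7-dien-4-ol | I/C=C(\C)C[C@H](O)CC(C)(C)C=C | intermediate
8 | isovanillic acid (3-hydroxy-4-methoxybenzoic acid) | COc1ccc(cc1O)C(=O)O | starting material
9 | tert-butyldimethylsilyl 3-[(tert-butyldimethylsilyl)oxy]-4-methoxybenzoate | COc1ccc(cc1O[Si](C)(C)C(C)(C)C)C(=O)O[Si](C)(C)C(C)(C)C | intermediate
10 | 3-[(tert-butyldimethylsilyl)oxy]-4-methoxybenzoic acid | COc1ccc(cc1O[Si](C)(C)C(C)(C)C)C(=O)O | intermediate
11 | (1E,4R)-1-iodo-2,6,6-trimethylocta-1,7-dien-4-yl 3-[(tert-butyldimethylsilyl)oxy]-4-methoxybenzoate | I/C=C(\C)C[C@H](OC(=O)c1ccc(OC)c(O[Si](C)(C)C(C)(C)C)c1)CC(C)(C)C=C | intermediate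
12 | 3-bromobut-3-en-1-ol | OCCC(Br)=C | starting material
13 | 2-bromo-4-iodobut-1-ene | ICCC(Br)=C | intermediate
14 | (3-bromobut-3-en-1-yl)zinc iodide | I[Zn]CCC(Br)=C | intermediate
15 | (5S,7E)-11-bromo-3,3,7-trimethyldodeca-1,7,11-trien-5-yl 3-[(tert-butyldimethylsilyl)oxy]-4-methoxybenzoate | C=C(Br)CC/C=C(\C)C[C@H](OC(=O)c1ccc(OC)c(O[Si](C)(C)C(C)(C)C)c1)CC(C)(C)C=C | intermediate
16 | (1S,3E,8E)-3,10,10-trimethyl-7-methylidenecycloundeca-3,8-dien-1-yl 3-[(tert-butyldimethylsilyl)oxy]-4-methoxybenzoate | C=C1/C=C/C(C)(C)C[C@@H](OC(=O)c2ccc(OC)c(O[Si](C)(C)C(C)(C)C)c2)C/C(C)=C/CC1 | intermediate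
17 | (1S,3E,8E)-3,10,10-trimethyl-7-methylidenecycloundeca-3,8-dien-1-yl 3-hydroxy-4-methoxybenzoate | C=C1/C=C/C(C)(C)C[C@@H](OC(=O)c2ccc(OC)c(O)c2)C/C(C)=C/CC1 | target

**Step count and risks**

Total steps: 9. Longest linear sequence: 7 steps (1, 2, 3, 5, 7, 8, 9).

Steps most likely to fail:

Step 8 (Heck macrocyclisation). What may go wrong is intermolecular coupling to oligomers, or re-addition of palladium hydride to the product with migration of the exocyclic diene into the ring. The fallback sets out from 15 and returns to the route at 16, and it makes the same ring bond by carbonyl addition. The monosubstituted vinyl group of 15 would be hydroborated with 9-BBN-H (THF, 0 °C → rt; the bromoalkene and the trisubstituted alkene should react far more slowly) to the B-alkyl-9-BBN adduct F1, which is oxidised in the same flask (NaBO3·4H2O) to the primary alcohol F2. Dess–Martin periodinane (NaHCO3, CH2Cl2) should give the aldehyde F3. A Nozaki–Hiyama–Kishi reaction (CrCl2, cat. NiCl2, DMSO/THF, 2 mM, rt → 50 °C) should then add the alkenyl bromide to the aldehyde and close the ring to the macrocyclic allylic alcohol F4, formed as both carbinol epimers. Both epimers converge on dehydration (Martin sulfurane, CH2Cl2, 0 °C → rt) to 16, because the carbinol carbon has hydrogens only on the side of the CMe2 carbon.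

Step 7 (Negishi coupling with the bifunctional zinc reagent). What may go wrong is insertion of palladium into the C–Br bond of 14 or of the product, leading to self-coupling of the reagent and poor discrimination between C–I and C–Br. The fallback sets out from 11 and returns to the route at 16, and it introduces the alkenyl electrophile only after the coupling. Compound 11 would be coupled under the same Negishi conditions with [2-(2-methyl-1,3-dioxolan-2-yl)ethyl]zinc bromide F5 (from commercial 2-(2-bromoethyl)-2-methyl-1,3-dioxolane, Zn, cat. I2, DMA, 80 °C) to the ketal F6. PPTS in wet acetone should free the methyl ketone F7. KHMDS and PhNTf2 (THF, −78 °C) should give the terminal, kinetically formed enol triflate F8. F8 would then be cyclised by the same 11-endo Heck closure (Pd(OAc)2, PPh3, Et3N, MeCN, 70 °C, 2 mM) to 16.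

Step 2 (asymmetric propargylboration). What may go wrong is poor facial selectivity with this α-unbranched, β-quaternary aliphatic aldehyde, or formation of some allenyl carbinol by loss of SE2′ regiocontrol. The fallback sets out from 2 and returns to the route at 5, and it replaces catalyst control by enzymatic resolution. A zinc-mediated Barbier propargylation of 2 (propargyl bromide, Zn, THF/sat. aq. NH4Cl, 0 °C) would give the racemic homopropargylic alcohol F9. A lipase-catalysed kinetic resolution (Amano PS or CAL-B, vinyl acetate, MTBE, rt) should acetylate the (R)-enantiomer, following the Kazlauskas rule, to the (R)-acetate F10 and leave (S)-5, which is separated by chromatography.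

Further compounds
F1 | step 8 | B-alkyl-9-BBN adduct of 15 (boron on the former terminal vinyl carbon; (E)-alkene and ester-bearing centre configured as in 15) | C=C(Br)CC/C=C(\C)C[C@H](OC(=O)c1ccc(OC)c(O[Si](C)(C)C(C)(C)C)c1)CC(C)(C)CCB1C2CCCC1CCC2
F2 | step 8 | primary alcohol, (7E)-11-bromo-1-hydroxy-3,3,7-trimethyldodeca-7,11-dien-5-yl 3-[(tert-butyldimethylsilyl)oxy]-4-methoxybenzoate (ester-bearing centre configured as in 15) | C=C(Br)CC/C=C(\C)C[C@H](OC(=O)c1ccc(OC)c(O[Si](C)(C)C(C)(C)C)c1)CC(C)(C)CCO
F3 | step 8 | aldehyde, (7E)-11-bromo-3,3,7-trimethyl-1-oxododeca-7,11-dien-5-yl 3-[(tert-butyldimethylsilyl)oxy]-4-methoxybenzoate (ester-bearing centre configured as in 15) | C=C(Br)CC/C=C(\C)C[C@H](OC(=O)c1ccc(OC)c(O[Si](C)(C)C(C)(C)C)c1)CC(C)(C)CC=O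
F4 | step 8 | macrocyclic allylic alcohol, (3E)-8-hydroxy-3,10,10-trimethyl-7-methylidenecycloundec-3-en-1-yl 3-[(tert-butyldimethylsilyl)oxy]-4-methoxybenzoate (ester-bearing centre configured as in 16; both C8 epimers) | C=C1C(O)CC(C)(C)C[C@@H](OC(=O)c2ccc(OC)c(O[Si](C)(C)C(C)(C)C)c2)C/C(C)=C/CC1
F5 | step 7 | [2-(2-methyl-1,3-dioxolan-2-yl)ethyl]zinc bromide | Br[Zn]CCC1(C)OCCO1
F6 | step 7 | ketal, (1E)-2,2-dimethyl-1-vinyl-type chain of 11 with the iodine replaced by a 2-(2-methyl-1,3-dioxolan-2-yl)ethyl group ((E)-alkene and ester-bearing centre configured as in 15) | CC1(CC/C=C(\C)C[C@H](OC(=O)c2ccc(OC)c(O[Si](C)(C)C(C)(C)C)c2)CC(C)(C)C=C)OCCO1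
F7 | step 7 | methyl ketone, (7E)-3,3,7-trimethyl-11-oxododeca-1,7-dien-5-yl 3-[(tert-butyldimethylsilyl)oxy]-4-methoxybenzoate (ester-bearing centre configured as in 15) | CC(=O)CC/C=C(\C)C[C@H](OC(=O)c1ccc(OC)c(O[Si](C)(C)C(C)(C)C)c1)CC(C)(C)C=C
F8 | step 7 | enol triflate, (7E)-3,3,7-trimethyl-11-{[(trifluoromethyl)sulfonyl]oxy}dodeca-1,7,11-trien-5-yl 3-[(tert-butyldimethylsilyl)oxy]-4-methoxybenzoate (ester-bearing centre configured as in 15) | C=C(OS(=O)(=O)C(F)(F)F)CC/C=C(\C)C[C@H](OC(=O)c1ccc(OC)c(O[Si](C)(C)C(C)(C)C)c1)CC(C)(C)C=C
F9 | step 2 | racemic 6,6-dimethyloct-7-en-1-yn-4-ol | C#CCC(O)CC(C)(C)C=C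
F10 | step 2 | (R)-6,6-dimethyloct-7-en-1-yn-4-yl acetate | C#CC[C@@H](OC(C)=O)CC(C)(C)C=C
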